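**Retrosynthetic overview**

1. Numbering (longipinane): C1 ketone, C2, C3 (CH–CH3), C4, C5, C6 (C bearing CH3 and C15H2OAc), C7 (OAng), C8, C9 (OH), C10 (C–CH3), C11; ring A = C1-C2-C3-C4-C5-C11, ring B = C5-C6-C7-C8-C9-C10-C11, ring C (cyclobutane) = C4-C5-C11-C10; on ring B the "A-face" carries ring A and the C6 methyl, the "H-face" carries H5, H11 and C15.
2. Endgame: selective acylations give C15 acetate, C7 angelate and free C9–OH; C7 is corrected by oxidation and C15–OH-directed reduction; the C3 methyl comes from cuprate addition to the C1-keto C2=C3 enone, which is the Stork–Danheiser transposition product of a C1-methoxy/C3-keto vinylogous ester.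
3. Key disconnection: the C4–C10 bond of ring C, closed last by anti opening of a C9–C10 epoxide by C4 of a silyl dienol ether. Enabling feature: C10 is quaternary and its neighbour C9 carries an oxygen anti to the C10–C4 bond (the imprint of an epoxide), while C4 is the α′ carbon of ring A once the carbonyl is parked at C3, held 1,3-cis to C10 across the C5–C11 fusion bond.
4. Precursor: cis-fused rings A/B. Ring A comes from a Diels–Alder reaction of 3-silyloxy-1,1-dimethoxybutadiene with a ring-B cycloheptenone (C10 ketone, C11=C5); ring B comes from ring-closing metathesis of a diene whose C6 and C7 centres are set by one iridium-catalysed tert-(hydroxy)prenylation.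
5. Order of ring formation: ring B (step 3), ring A (step 7), ring C (step 13).

Key step: step 13

Remark (assumption on the chemistry): the iridium-catalysed tert-(hydroxy)prenylation is taken to be anti-selective (C7–OH anti to the C15 hydroxymethyl in the zigzag through the vinyl group) and to tolerate the remote terminal alkene of 1. This deliberately gives the C7 epimer, whose cis-fused acetonide steers the later steps; C7 is inverted in steps 17–18.

**Route**

Step 1
Reactants: 1 hex-5-en-1-ol; 2 2-methyl-2-vinyloxirane (racemic)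
Product: 3 (2S,3S)-2-ethenyl-2-methyloct-7-ene-1,3-diol (octene C1 = C15, C2 = C6, C3 = C7)
Conditions: [Ir(cod)Cl]2 (2.5 mol %), Tol-BINAP (5 mol %, the enantiomer that gives the 2S,3S diol), 4-cyano-3-nitrobenzoic acid (10 mol %), K3PO4 (5 mol %), THF, 60 °C
Reagents that add atoms: none
Why: Iridium-catalysed transfer-hydrogenative tert-(hydroxy)prenylation; alcohol dehydrogenation and reductive opening of the vinyl epoxide give an aldehyde/σ-allyliridium pair that combines through a chair-like transition state, so the C6 quaternary centre is set by the catalyst (S, as in the target) and the C7 carbinol anti to the C15 hydroxymethyl.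

Step 2
Reactants: 3 (2S,3S)-2-ethenyl-2-methyloct-7-ene-1,3-diol
Product: 4 (4S,5S)-5-ethenyl-2,2,5-trimethyl-4-(pent-4-en-1-yl)-1,3-dioxane
Conditions: 2,2-dimethoxypropane, PPTS (cat.), CH2Cl2, rt
Reagents that add atoms: 2,2-dimethoxypropane, COC(C)(C)OC
Why: Acid-catalysed acetalisation of the 1,3-diol gives the six-membered acetonide that will be cis-fused to ring B; no stereocentre is touched.

Step 3
Reactants: 4 (4S,5S)-5-ethenyl-2,2,5-trimethyl-4-(pent-4-en-1-yl)-1,3-dioxane
Product: 5 (4aS,9aS)-2,2,4a-trimethyl-4,4a,7,8,9,9a-hexahydrocyclohepta[d][1,3]dioxine (ring B with C5=C11, cis-fused C6/C7 acetonide)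
Conditions: second-generation Grubbs catalyst (5 mol %), CH2Cl2 (0.005 M), 40 °C
Reagents that add atoms: none
Why: Ring-closing metathesis of the two terminal alkenes, held cis on the dioxane, closes the seven-membered ring B with loss of ethene.

Step 4
Reactants: 5 (4aS,9aS)-2,2,4a-trimethyl-4,4a,7,8,9,9a-hexahydrocyclohepta[d][1,3]dioxine
Product: 6 (4aS,9aS)-2,2,4a-trimethyl-4a,8,9,9a-tetrahydrocyclohepta[d][1,3]dioxin-7(4H)-one (ring-B enone: C10 ketone, C11=C5)
Conditions: Rh2(cap)4 (1 mol %; cap = caprolactamate), t-BuOOH (5 equiv), K2CO3, CH2Cl2, rt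
Reagents that add atoms: tert-butyl hydroperoxide, CC(C)(C)OO
Why: Dirhodium-catalysed allylic C–H oxidation occurs at C10, the only allylic methylene (the other allylic carbon, C6, is quaternary), and gives the enone.

Step 5
Reactants: 7 1,1-dimethoxyethene; 8 acetyl chloride
Product: 9 4,4-dimethoxybut-3-en-2-one
Conditions: Et3N, Et2O, 0 °C to rt
Reagents that add atoms: none
Why: C-acylation of the electron-rich ketene acetal followed by loss of HCl to the amine gives the acyl ketene acetal.

Step 6
Reactants: 9 4,4-dimethoxybut-3-en-2-one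
Product: 10 3-(tert-butyldimethylsilyloxy)-1,1-dimethoxybuta-1,3-diene
Conditions: TBSOTf, Et3N, Et2O, 0 °C
Reagents that add atoms: tert-butyldimethylsilyl triflate, CC(C)(C)[Si](C)(C)OS(=O)(=O)C(F)(F)F
Why: Soft enolisation of the methyl ketone and O-silylation give the 2-silyloxy diene (silyl enol ether formation).

Step 7
Reactants: 6 ring-B enone; 10 3-(tert-butyldimethylsilyloxy)-1,1-dimethoxybuta-1,3-diene
Product: 11 cis-fused A/B adduct: C10 ketone, C1 dimethyl ketal, C2=C3 with C3–OTBS, H5 and H11 cis on the H-face, C6 methyl on the A-face, C6/C7 acetonide on the H-face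
Conditions: toluene, 80 °C, sealed tube; chromatography on Et3N-deactivated silica
Reagents that add atoms: none
Why: Diels–Alder reaction in which the doubly activated CH2 terminus of the diene bonds to the β-carbon C5 and the ketene-acetal terminus to C11; suprafacial addition makes H5/H11 cis, and the diene adds to the convex face of the cis-fused dioxane–cycloheptenone, anti to the acetonide ring and syn to the C6 methyl.

Step 8
Reactants: 11 cis-fused A/B adduct
Product: 12 C9=C10 enol triflate (C10–OTf) of 11
Conditions: KN(SiMe3)2, THF, −78 °C; then PhNTf2, −78 to 0 °C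
Reagents that add atoms: N-phenylbis(trifluoromethanesulfonimide), O=S(=O)(N(c1ccccc1)S(=O)(=O)C(F)(F)F)C(F)(F)F
Why: Kinetic deprotonation by the bulky amide occurs at the C9 methylene and not at the hindered C11 methine next to the ketal, and O-triflation fixes the C9=C10 enolate (kinetic enolate trapping).

Step 9
Reactants: 12 C9=C10 enol triflate
Product: 13 C9=C10 alkene with the C10 methyl; ring A still C3 silyl enol ether and C1 dimethyl ketal
Conditions: MeMgBr, Fe(acac)3 (5 mol %), THF/NMP, −30 °C
Reagents that add atoms: methylmagnesium bromide, C[Mg]Br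
Why: Iron-catalysed Kumada-type cross-coupling of the alkenyl triflate installs the C10 methyl without moving the double bond; silyl enol ether, ketal and acetonide are inert to the Grignard reagent at this temperature.

Step 10
Reactants: 13 C10-methyl alkene
Product: 14 vinylogous ester: ring A = C1–OMe, C1=C2, C3=O; ring B = C9=C10(CH3); C6/C7 acetonide
Conditions: Bu4NF, THF, 0 °C to rt
Reagents that add atoms: none
Why: Fluoride cleaves the silyl enol ether and the liberated C3 enolate expels methoxide from the C1 ketal (E1cB), giving the 3-methoxy enone without touching the acetonide or the isolated alkene.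

Step 11
Reactants: 14 vinylogous ester
Product: 15 H-face C9–C10 epoxide of 14 (epoxide oxygen cis to H11, trans to C4)
Conditions: mCPBA, NaHCO3, CH2Cl2, 0 °C
Reagents that add atoms: 3-chloroperbenzoic acid, OOC(=O)c1cccc(Cl)c1
Why: Prilezhaev epoxidation of the electron-rich trisubstituted alkene in preference to the deactivated vinylogous-ester double bond; the peracid approaches ring B anti to the allylic C11–C1 bond, on the face of H11.

Step 12
Reactants: 15 epoxy vinylogous ester
Product: 16 C3 tert-butyldimethylsilyl dienol ether of 15 (C4=C3–OTBS, C2=C1–OMe; epoxide and acetonide unchanged)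
Conditions: LiN(iPr)2, THF, −78 °C; then TBSCl, DMPU, −78 to 0 °C; non-aqueous work-up (pentane, filtration), used at once
Reagents that add atoms: tert-butyldimethylsilyl chloride, CC(C)(C)[Si](C)(C)Cl
Why: Kinetic deprotonation of the vinylogous ester takes the α′ proton at C4 (the Stork–Danheiser enolisation mode), not the γ proton at C11 that would open the epoxide, and O-silylation gives the cross-conjugated silyl dienol ether.

Step 13
Reactants: 16 C3 silyl dienol ether with H-face C9–C10 epoxide
Product: 17 tricyclic vinylogous ester: ring C closed (C4–C10 bond); C9–OTBS on the H-face, anti to C10–C4; C10 methyl syn to the C1–C2–C3 bridge; ring A = C1–OMe, C1=C2, C3=O; C6/C7 acetonide (7-epi)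
Conditions: TBSOTf (0.2 equiv), 2,6-di-tert-butyl-4-methylpyridine (0.3 equiv), CH2Cl2, −78 to −30 °C
Reagents that add atoms: none
Why: Proposed new method: TBSOTf silylates the epoxide oxygen, the tertiary C10–O bond lengthens, and C4 of the cyclic 1-methoxy-3-silyloxy diene, held 1,3-cis to C10 across the C5–C11 bond of the cis-fused bicycle, attacks C10 opposite the leaving oxygen; the resulting C3 silyloxocarbenium ion returns its silyl cation to triflate, which regenerates the catalyst and leaves the vinylogous ester. The closest known reaction types are the Lewis-acid-promoted epoxide-initiated cyclisation terminated by a silyl enol ether (known for six-membered rings), the Mukaiyama-type four-membered closure in stepwise enol-silane cyclobutane annulations, and the anionic 4-exo-tet epoxide opening of epoxynitriles; this combination of ring size and nucleophile is new. Ring C (C4, C5, C11, C10) is closed in the 4-exo-tet mode with respect to the epoxide (C9 stays outside the new ring), and no other ring is formed. C10 is set by stereospecific inversion at the epoxide carbon, C4 can bond only on the face that the cis ring fusion allows, and C9 keeps its epoxide configuration so that its silyloxy group ends anti to the new C10–C4 bond, as in the target. The step needs C10–O rather than C9–O cleavage (secured by the tertiary, methyl-bearing C10), attack through C4 rather than C2 (secured by the polarisation of the 1-methoxy-3-silyloxy diene), and capture faster than hydride shift or proton loss at the incipient C10 cation (favoured by the enforced proximity, the nucleophilic diene, low temperature and the hindered pyridine buffer). Because the charge ends on oxygen at C3 and is quenched by silyl transfer, no cyclobutylcarbinyl cation forms and Wagner–Meerwein drift of the pinane-type skeleton is avoided.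

Step 14
Reactants: 17 tricyclic vinylogous ester
Product: 19 tricyclic enone: C1=O, C2=C3 (C3–H); C9–OTBS; C6/C7 acetonide, via 3-hydroxy enol ether 18 (not isolated)
Conditions: iBu2AlH, CH2Cl2, −78 °C; then aq. oxalic acid, THF, 0 °C
Reagents that add atoms: water, O
Why: Stork–Danheiser transposition: 1,2-reduction of the vinylogous-ester carbonyl and mild acid hydrolysis of the 3-methoxy allylic alcohol move the carbonyl to C1; the transient C3 carbinol is destroyed, so its configuration does not matter, and the acetonide survives the brief mild acid.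

Step 15
Reactants: 19 tricyclic enone
Product: 20 tricyclic C1 ketone with the C3 methyl syn to the C5 bridge (target configuration at C3); C9–OTBS; C6/C7 acetonide (7-epi)
Conditions: Me2CuLi (from MeLi and CuI), Et2O, −78 to −30 °C; then H2O
Reagents that add atoms: lithium dimethylcuprate, [Li+].C[Cu-]C
Why: Conjugate addition of the cuprate to the bicyclo[3.1.1]heptenone occurs at C3 from the face of the C5 bridge (syn H) rather than the C10 bridge (syn methyl), which places the C3 methyl on the C5 side as in the target.

Step 16
Reactants: 20 tricyclic ketone acetonide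
Product: 21 7-epi diol: C7–OH on the H-face (cis to C15), C15–OH, C9–OTBS, C1 ketone
Conditions: AcOH/H2O (4:1), 40 °C
Reagents that add atoms: none
Why: Acetal hydrolysis removes the 1,3-dioxane while the hindered secondary silyl ether at C9 survives.

Step 17
Reactants: 21 7-epi diol
Product: 22 C7 ketone with free C15–OH; C9–OTBS; C1 ketone
Conditions: NaOCl (aq.), AcOH, 0 °C to rt
Reagents that add atoms: none
Why: Hypochlorite in acetic acid oxidises secondary alcohols much faster than primary ones, so the C7 carbinol becomes the ketone and the neopentyl C15 hydroxyl is kept.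

Step 18
Reactants: 22 C7 ketone
Product: 23 diol with the target C7 configuration (C7–OH on the A-face, cis to the C6 methyl), C15–OH, C9–OTBS, C1 ketone
Conditions: Me4NBH(OAc)3, MeCN/AcOH (1:1), −30 °C
Reagents that add atoms: none
Why: Evans–Saksena reduction: the borohydride exchanges onto the C15 hydroxyl and delivers hydride to the C7 carbonyl from the C15 face, so the new hydroxyl is trans to C15 as in the target; the undirected C1 ketone is not reduced by this reagent.

Step 19
Reactants: 23 C7,C15-diol
Product: 24 C15 acetate with free C7–OH; C9–OTBS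
Conditions: Ac2O, pyridine, CH2Cl2, −20 °C
Reagents that add atoms: acetic anhydride, CC(=O)OC(C)=O
Why: The primary C15 hydroxyl is acetylated selectively over the hindered secondary neopentyl C7 hydroxyl (steric differentiation in acylation).

Step 20
Reactants: 24 C15 acetate; 25 angelic acid ((Z)-2-methylbut-2-enoic acid)
Product: 27 C7 angelate, C15 acetate, C9–OTBS tricyclic ketone, via angelic 2,4,6-trichlorobenzoic anhydride 26 (not isolated)
Conditions: 25, 2,4,6-trichlorobenzoyl chloride, Et3N, toluene, rt; then 24, 80 °C
Reagents that add atoms: none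
Why: Yamaguchi esterification through the mixed anhydride acylates the hindered C7 hydroxyl and transfers the angeloyl group without Z-to-E isomerisation when no nucleophilic amine catalyst is present.

Step 21
Reactants: 27 C9 silyl ether
Product: 28 CNP0212099.1 (target)
Conditions: HF·pyridine, THF, 0 °C to rt
Reagents that add atoms: none
Why: Fluoride-mediated desilylation frees the C9 hydroxyl without cleaving or migrating the two esters.

**Compound list**

1 | hex-5-en-1-ol | C=CCCCCO | starting material
2 | 2-methyl-2-vinyloxirane (racemic) | CC1(C=C)CO1 | starting material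
3 | (2S,3S)-2-ethenyl-2-methyloct-7-ene-1,3-diol | C=CCCC[C@H](O)[C@](C)(CO)C=C | intermediate
4 | (4S,5S)-5-ethenyl-2,2,5-trimethyl-4-(pent-4-en-1-yl)-1,3-dioxane | C=CCCC[C@@H]1OC(C)(C)OC[C@]1(C)C=C | intermediate
5 | (4aS,9aS)-2,2,4a-trimethyl-4,4a,7,8,9,9a-hexahydrocyclohepta[d][1,3]dioxine | C[C@]12COC(C)(C)O[C@H]1CCCC=C2 | intermediate
6 | (4aS,9aS)-2,2,4a-trimethyl-4a,8,9,9a-tetrahydrocyclohepta[d][1,3]dioxin-7(4H)-one | C[C@]12COC(C)(C)O[C@H]1CCC(=O)C=C2 | intermediate
7 | 1,1-dimethoxyethene | C=C(OC)OC | starting material
8 | acetyl chloride | CC(Cl)=O | starting material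
9 | 4,4-dimethoxybut-3-en-2-one | CC(=O)C=C(OC)OC | intermediate
10 | 3-(tert-butyldimethylsilyloxy)-1,1-dimethoxybuta-1,3-diene | C=C(O[Si](C)(C)C(C)(C)C)C=C(OC)OC | intermediate
11 | cis-fused A/B adduct (C10 ketone, C1 dimethyl ketal, C3 silyl enol ether, 6,7-acetonide) | CC1(C)OC[C@@]2(C)[C@H](CCC(=O)[C@H]3[C@@H]2CC(O[Si](C)(C)C(C)(C)C)=CC3(OC)OC)O1 | intermediate
12 | C9=C10 enol triflate of 11 | CC1(C)OC[C@@]2(C)[C@H](CC=C(OS(=O)(=O)C(F)(F)F)[C@H]3[C@@H]2CC(O[Si](C)(C)C(C)(C)C)=CC3(OC)OC)O1 | intermediate
13 | C10-methyl C9=C10 alkene (ring A as in 11) | CC1(C)OC[C@@]2(C)[C@H](CC=C(C)[C@H]3[C@@H]2CC(O[Si](C)(C)C(C)(C)C)=CC3(OC)OC)O1 | intermediate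
14 | bicyclic vinylogous ester (C1–OMe, C1=C2, C3=O; C9=C10 alkene) | CC1(C)OC[C@@]2(C)[C@H](CC=C(C)[C@H]3[C@@H]2CC(=O)C=C3OC)O1 | intermediate
15 | H-face C9–C10 epoxide of 14 | CC1(C)OC[C@@]2(C)[C@H](C[C@H]4O[C@@]4(C)[C@H]3[C@@H]2CC(=O)C=C3OC)O1 | intermediate
16 | C3 tert-butyldimethylsilyl dienol ether of 15 | CC1(C)OC[C@@]2(C)[C@H](C[C@H]4O[C@@]4(C)[C@H]3[C@@H]2C=C(O[Si](C)(C)C(C)(C)C)C=C3OC)O1 | intermediate
17 | tricyclic vinylogous ester (ring C closed, C9–OTBS, 6,7-acetonide) | CC4(C)O[C@H]1C[C@@H](O[Si](C)(C)C(C)(C)C)[C@]2(C)[C@@H]3[C@@H]([C@H]2C(OC)=CC3=O)[C@@]1(C)CO4 | intermediate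
18 | 3-hydroxy enol ether from 17 (C3 carbinol configuration not controlled) | CC4(C)O[C@H]1C[C@@H](O[Si](C)(C)C(C)(C)C)[C@]2(C)[C@@H]3[C@@H]([C@H]2C(OC)=CC3O)[C@@]1(C)CO4 | intermediate (not isolated)
19 | tricyclic enone (C1=O, C2=C3) | CC4(C)O[C@H]1C[C@@H](O[Si](C)(C)C(C)(C)C)[C@]2(C)[C@@H]3[C@@H]([C@H]2C(=O)C=C3)[C@@]1(C)CO4 | intermediate
20 | tricyclic C1 ketone with C3 methyl (acetonide, 7-epi) | CC4(C)O[C@H]1C[C@@H](O[Si](C)(C)C(C)(C)C)[C@]2(C)[C@@H]3[C@@H]([C@H]2C(=O)C[C@H]3C)[C@@]1(C)CO4 | intermediate
21 | 7-epi C7,C15-diol, C9–OTBS | O[C@H]1C[C@@H](O[Si](C)(C)C(C)(C)C)[C@]2(C)[C@@H]3[C@@H]([C@H]2C(=O)C[C@H]3C)[C@@]1(C)CO | intermediate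
22 | C7 ketone, C15–OH, C9–OTBS | O=C1C[C@@H](O[Si](C)(C)C(C)(C)C)[C@]2(C)[C@@H]3[C@@H]([C@H]2C(=O)C[C@H]3C)[C@@]1(C)CO | intermediate
23 | C7,C15-diol with target C7 configuration, C9–OTBS | O[C@@H]1C[C@@H](O[Si](C)(C)C(C)(C)C)[C@]2(C)[C@@H]3[C@@H]([C@H]2C(=O)C[C@H]3C)[C@@]1(C)CO | intermediate
24 | C15 acetate, C7–OH, C9–OTBS | O[C@@H]1C[C@@H](O[Si](C)(C)C(C)(C)C)[C@]2(C)[C@@H]3[C@@H]([C@H]2C(=O)C[C@H]3C)[C@@]1(C)COC(C)=O | intermediate
25 | angelic acid ((Z)-2-methylbut-2-enoic acid) | C/C=C(/C)C(=O)O | starting material
26 | angelic 2,4,6-trichlorobenzoic anhydride | C/C=C(/C)C(=O)OC(=O)c1c(Cl)cc(Cl)cc1Cl | intermediate (not isolated)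
27 | C7 angelate, C15 acetate, C9–OTBS | C/C=C(/C)C(=O)O[C@@H]1C[C@@H](O[Si](C)(C)C(C)(C)C)[C@]2(C)[C@@H]3[C@@H]([C@H]2C(=O)C[C@H]3C)[C@@]1(C)COC(C)=O | intermediate
28 | CNP0212099.1 | C/C=C(/C)C(=O)O[C@@H]1C[C@@H](O)[C@]2(C)[C@@H]3[C@@H]([C@H]2C(=O)C[C@H]3C)[C@@]1(C)COC(C)=O | target

**Step count and risks**

Total steps: 21. Longest linear sequence: 19 steps (1 to 28 through steps 1–4 and 7–21; steps 5 and 6 make the diene).

Steps most likely to fail:

Step 13. The silyl-activated epoxide may rearrange by hydride shift to a C9 ketone or lose a proton to an allylic silyl ether faster than C4 reaches C10, or the dienol ether may be protodesilylated. The fallback reverses the polarity and uses known chemistry; it sets out from 16 and returns at 17. Bromination of 16 with NBS should give the C4-bromo vinylogous ester F1. A Meinwald rearrangement of its epoxide (MgBr2·OEt2) should give the C9 ketone with a C10–H, F2. KOtBu in t-BuOH/THF should form the more substituted C10 enolate, which displaces the activated C4 bromide in an intramolecular ketone alkylation (the classical enolate/halide closure of bicyclo[3.1.1]heptanones) to give the tricyclic C9 ketone F3. NaBH4 at low temperature should reduce the C9 ketone, not the vinylogous ester, from the face opposite the cis-fused acetonide to give the C9 alcohol F4, and TBSOTf/2,6-lutidine returns to 17.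

Step 7. The cycloaddition may be slow or poorly face-selective because the β-carbon C5 of enone 6 is flanked by the quaternary C6, and the acid-sensitive diene may decompose first. The fallback sets out from 6 and returns at 11. Bromination and dehydrobromination (Br2, then Et3N) should give the 2-bromo enone F5 (bromine on C11), a much more reactive dienophile. Its cycloaddition with 10 should give the C11-bromo adduct F6. Tin hydride reduction (Bu3SnH, AIBN) should then deliver hydrogen to the C11 radical on the convex face and return to 11.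

Step 17. The primary C15 hydroxyl may be over-oxidised, the C1 ketone may be chlorinated at its α-position, or the β-hydroxy ketone may lose formaldehyde by retro-aldol cleavage. The fallback sets out from 21 and returns at 22. Selective silylation of the primary hydroxyl (Et3SiCl, imidazole, −40 °C) should give the C15 triethylsilyl ether F7. Dess–Martin oxidation should give the C7 ketone F8. Mild acid (AcOH/THF/H2O) should remove the primary triethylsilyl group in the presence of the hindered C9 silyl ether and return to 22.

**Further compounds**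

F1 | step 13 | C4-bromo vinylogous ester with C9–C10 epoxide (C4 configuration not fixed) | CC1(C)OC[C@@]2(C)[C@H](C[C@H]4O[C@@]4(C)[C@H]3[C@@H]2C(Br)C(=O)C=C3OC)O1
F2 | step 13 | C9 ketone with C10–H and C4 bromide (C10 and C4 configurations not fixed) | CC1(C)OC[C@@]2(C)[C@H](CC(=O)C(C)[C@H]3[C@@H]2C(Br)C(=O)C=C3OC)O1
F3 | step 13 | tricyclic C9 ketone vinylogous ester (ring C closed) | CC4(C)O[C@H]1CC(=O)[C@]2(C)[C@@H]3[C@@H]([C@H]2C(OC)=CC3=O)[C@@]1(C)CO4
F4 | step 13 | tricyclic C9 alcohol vinylogous ester | CC4(C)O[C@H]1C[C@@H](O)[C@]2(C)[C@@H]3[C@@H]([C@H]2C(OC)=CC3=O)[C@@]1(C)CO4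
F5 | step 7 | 2-bromo enone (C11–Br) of 6 | C[C@]12COC(C)(C)O[C@H]1CCC(=O)C(Br)=C2
F6 | step 7 | C11-bromo Diels–Alder adduct | CC1(C)OC[C@@]2(C)[C@H](CCC(=O)[C@@]3(Br)[C@@H]2CC(O[Si](C)(C)C(C)(C)C)=CC3(OC)OC)O1
F7 | step 17 | C15 triethylsilyl ether of 21 | O[C@H]1C[C@@H](O[Si](C)(C)C(C)(C)C)[C@]2(C)[C@@H]3[C@@H]([C@H]2C(=O)C[C@H]3C)[C@@]1(C)CO[Si](CC)(CC)CC
F8 | step 17 | C7 ketone, C15 triethylsilyl ether | O=C1C[C@@H](O[Si](C)(C)C(C)(C)C)[C@]2(C)[C@@H]3[C@@H]([C@H]2C(=O)C[C@H]3C)[C@@]1(C)CO[Si](CC)(CC)CC
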